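Crossing between the phases moves material without destroying it, so the two forms of the reagent together stay at the charge until reaction takes some.

    target ⇌ product in the second phase, rate k1*([target] - [product in the second phase]/K1) per volume of the first phase (K1 = 1.9, k1 = 0.54 s⁻¹)
    reagent in the reaction phase ⇌ reagent in the second phase, rate k2*([reagent in the reaction phase] - [reagent in the second phase]/K2) per volume of the first phase (K2 = 8.5, k2 = 1.7 s⁻¹)
    substrate + reagent in the reaction phase ⇌ target (K3 = 670 L mol⁻¹, k3 = 44 L mol⁻¹ s⁻¹)
    target → decomposed product (k4 = 0.0083 s⁻¹)
    2 reagent in the reaction phase → self-condensation product (k5 = 5.6 L mol⁻¹ s⁻¹)

substrate 1.0 mM; reagent in the second phase 0.950 equiv; time 12 s; volume of the second phase over the first 1.0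

- what is said of target includes product in the second phase
- two of one species on the left: rate k times its square, two consumed each time
- in the second phase: reagent in the second phase, product in the second phase; everything else is in the first
- charges count per volume of the first phase; a concentration in a rate is the amount of a species over the volume of its own phase; every rate counts per litre of the first phase
- run time (flask): 12 s

1. the target and product in the second phase together standing at 12 s, as a percentage of the substrate charged
2. the change that raises the amount of target and product in the second phase together at 12 s, in percent of the substrate charged most ("none" if none brings more than 2 percentage points) (Friday's / Tuesday's / Thursday's / none)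
3. amount of target and product in the second phase together at 12 s, in percent of the substrate charged, after Thursday's

Ines calls the crossing of the reagent the rate-limiting step. The reaction phase starts without reagent and 89.5 % of it belongs in the second phase at balance, so she expects Tuesday's or Friday's to pay. Her number is the opening feed across the boundary, 0.190 mM s⁻¹.

Marek counts half-lives. The reagent's crossing relaxes with a half-life of 0.365 s and the target's with 0.841 s, so the run of 12 s holds 32.9 reagent half-lives. After those, the reagent in the reaction phase stands near b, the reagent charge over one plus partition ratio times volume ratio: 0.100 mM.

Substrate then reacts pseudo-first-order with forward constant f, the rate constant of the addition times b: 0.00440 s⁻¹. That demands 0.00440 mM s⁻¹, which is less than Ines's opening feed.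

Target goes back with constant r, the reverse constant times its reaction-phase share: 0.0226 s⁻¹, which is faster than f. Marek's quantity is therefore the approach half-life τ, ln(2) over f plus r: 25.6 s, longer than the crossings and longer than the run. The plateau of this reckoning is f/(f+r), here 16.3 %.

My own reckoning, the plateau times one minus the decay over the run, gives 4.51 %. Doubling f for Thursday's gives 8.80 %.

The forecast, on Marek's side, says 4 %, picks Thursday's and gives 7.7 % after it, lower than my figures, with the words “Faster transfer therefore gains little”.

The flask stands at 3.92 %, and Thursday's wins with 7.67 %, a gain of 3.7 percentage points against 0.11 points for Tuesday's and 0.081 points for Friday's. Ines keeps the opening: at 1.20 s the flask holds 0.306 % of target and product in the second phase together, where f times that time gives 0.528 %. For the neighbour flask with 2.5 mM of substrate, equivalents held, b becomes 0.250 mM, τ shortens to 20.6 s, and the reckoning gives 10.9 %; that flask stands at 8.99 %.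

The numbers of this flask come from no measurement; the rest is arithmetic.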